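**Retrosynthetic overview**

- The target is a flavone: ring A carries 5,7-OH and 6-OMe, ring C is the pyranone with OMe on C3, and ring B carries 4'-OH and 3',5'-prenyl groups. The prenyl groups (double Stille coupling on a 3',5'-diiodide), the ring A MOM ethers and the C3 methoxy group (C–O coupling of a C3 bromide) are dealt with last.
- Feature on which the route rests: in ring C the heteroatom-bearing carbon C3 sits between C2 (bound to O1 and the aryl group) and the carbonyl carbon C4. Taking C3 out leaves a 2-aryl-3-oxybenzofuran, so ring C is a furan ring plus one inserted carbon.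
- Key disconnection: 3-bromoflavone ⇒ 2-aryl-3-(triethylsiloxy)benzofuran + CBr2 (cyclopropanation of C2=C3, then opening with loss of bromide and the silyl group).
- The 2-arylbenzofuran-3-one comes from a Parham cyclisation of an α-aryloxy arylacetate. This is assembled from symmetrical 4-methoxy-3,5-bis(MOM-oxy)phenol (from 2-methoxyresorcinol) and an α-bromo ester (from 4-(benzyloxy)phenylacetic acid). The symmetry of the phenol fixes O1 on C8a next to C8–H.
- Ring order: rings A and B are bought; the furan ring is closed in step 8 and enlarged to the pyranone ring C in step 10.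

Key step: step 10

Remark: the target has no stereocentre; the α-bromo ester, the α-aryloxy ester, the benzofuranone and the cyclopropane intermediate are racemic and their stereocentres are erased on the way.

**Route**

Step 1
Reactants: 1 2-methoxyresorcinol
Product: 2 2-methoxy-1,3-bis(methoxymethoxy)benzene
Conditions: MOMCl (2.5 equiv), i-Pr2NEt, CH2Cl2, 0 °C → rt
Reagents that add atoms: chloromethyl methyl ether, COCCl
Why: Williamson-type O-alkylation of both phenols gives MOM acetals that withstand the bases, organolithium, carbene and palladium steps that follow.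

Step 2
Reactants: 2 2-methoxy-1,3-bis(methoxymethoxy)benzene
Product: 3 2-[4-methoxy-3,5-bis(methoxymethoxy)phenyl]-4,4,5,5-tetramethyl-1,3,2-dioxaborolane
Conditions: [Ir(OMe)(cod)]2 (1.5 mol%), 4,4'-di-tert-butyl-2,2'-bipyridine (3 mol%), B2pin2 (1.0 equiv), THF, 80 °C
Reagents that add atoms: bis(pinacolato)diboron, CC1(C)OB(OC1(C)C)B1OC(C)(C)C(C)(C)O1
Why: Iridium-catalysed C–H borylation is governed by sterics, and in this 1,2,3-trisubstituted benzene only C5–H has no ortho substituent, so boron should enter there alone.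

Step 3
Reactants: 3 2-[4-methoxy-3,5-bis(methoxymethoxy)phenyl]-4,4,5,5-tetramethyl-1,3,2-dioxaborolane
Product: 4 4-methoxy-3,5-bis(methoxymethoxy)phenol
Conditions: 30% aq. H2O2, NaOH, THF–H2O, 0 °C → rt
Reagents that add atoms: hydrogen peroxide, OO
Why: Alkaline hydroperoxide oxidation of an arylboronate (1,2-shift of the aryl group from boron to oxygen) should give the symmetrical phenol at the borylated position without touching the acetals.

Step 4
Reactants: 4 4-methoxy-3,5-bis(methoxymethoxy)phenol
Product: 5 2-bromo-4-methoxy-3,5-bis(methoxymethoxy)phenol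
Conditions: NBS (1.0 equiv), CH2Cl2, −78 °C → −40 °C
Reagents that add atoms: N-bromosuccinimide, O=C1CCC(=O)N1Br
Why: Electrophilic aromatic bromination; the two free positions are equivalent by symmetry and ortho to the hydroxyl, so one equivalent of NBS at low temperature should give a single monobromide.

Step 5
Reactants: 6 4-(benzyloxy)phenylacetic acid
Product: 7 methyl [4-(benzyloxy)phenyl]acetate
Conditions: MeOH, H2SO4 (cat.), reflux
Reagents that add atoms: methanol, CO
Why: Fischer esterification; the benzyl aryl ether is stable to catalytic acid in methanol.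

Step 6
Reactants: 7 methyl [4-(benzyloxy)phenyl]acetate
Product: 9 racemic methyl 2-[4-(benzyloxy)phenyl]-2-bromoacetate, via silyl ketene acetal 8 (not isolated)
Conditions: LiHMDS (1.1 equiv) added to 7 and TMSCl (1.2 equiv), THF, −78 °C; then NBS (1.05 equiv), −78 → 0 °C
Reagents that add atoms: N-bromosuccinimide, O=C1CCC(=O)N1Br
Why: Enolisation with in situ O-silylation followed by electrophilic α-bromination of the silyl ketene acetal places bromine only at the ester α-carbon and avoids radical conditions that could attack the benzyl ether CH2.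

Step 7
Reactants: 5 2-bromo-4-methoxy-3,5-bis(methoxymethoxy)phenol; 9 racemic methyl 2-[4-(benzyloxy)phenyl]-2-bromoacetate
Product: 10 racemic methyl 2-[4-(benzyloxy)phenyl]-2-[2-bromo-4-methoxy-3,5-bis(methoxymethoxy)phenoxy]acetate
Conditions: K2CO3, DMF, rt
Reagents that add atoms: none
Why: Williamson ether synthesis, SN2 attack of the phenoxide on an activated benzylic α-bromo ester; the new stereocentre is racemic and is removed in step 9.

Step 8
Reactants: 10 racemic methyl 2-[4-(benzyloxy)phenyl]-2-[2-bromo-4-methoxy-3,5-bis(methoxymethoxy)phenoxy]acetate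
Product: 12 racemic 2-[4-(benzyloxy)phenyl]-5-methoxy-4,6-bis(methoxymethoxy)-1-benzofuran-3(2H)-one, via aryllithium 11 (not isolated)
Conditions: t-BuLi (2.05 equiv), THF–Et2O, −100 → −40 °C; then AcOH
Reagents that add atoms: none
Why: Parham cyclisation: bromine–lithium exchange with t-BuLi at −100 °C should outrun deprotonation, and the aryllithium should attack the ester in a 5-exo-trig acyl substitution, the intramolecular alternative (transfer of the α-hydrogen) being a strained 1,4-shift.

Step 9
Reactants: 12 racemic 2-[4-(benzyloxy)phenyl]-5-methoxy-4,6-bis(methoxymethoxy)-1-benzofuran-3(2H)-one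
Product: 13 {[2-(4-benzyloxyphenyl)-5-methoxy-4,6-bis(methoxymethoxy)-1-benzofuran-3-yl]oxy}triethylsilane
Conditions: TESCl, Et3N, DMAP (cat.), CH2Cl2, 0 °C → rt, under argon
Reagents that add atoms: chlorotriethylsilane, CC[Si](Cl)(CC)CC
Why: Silyl enol ether formation; the ketone is strongly acidic because its enol is an aromatic 3-hydroxybenzofuran, so O-silylation with an amine base should be fast and should remove the C2 stereocentre.

Step 10
Reactants: 13 {[2-(4-benzyloxyphenyl)-5-methoxy-4,6-bis(methoxymethoxy)-1-benzofuran-3-yl]oxy}triethylsilane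
Product: 15 2-[4-(benzyloxy)phenyl]-3-bromo-6-methoxy-5,7-bis(methoxymethoxy)-4H-chromen-4-one, via dibromocyclopropane adduct 14 (not isolated)
Conditions: CHBr3 (2 equiv), KOtBu (2.5 equiv), toluene–hexane, −30 °C → rt
Reagents that add atoms: bromoform, BrC(Br)Br
Why: Proposed new method: dibromocarbene, set free from bromoform by KOtBu, is an electrophilic singlet carbene and should add in a concerted [2+1] fashion to the C2=C3 bond of 13, an enol ether that carries the ring oxygen on C2 and the siloxy group on C3 and is the most nucleophilic π bond present, to give the cis-fused dibromocyclopropane 14. In 14 the old C2–C3 bond should break in a disrotatory two-electron electrocyclic opening concerted with departure of the endo bromide (cyclopropyl-to-allyl cation), the charge being taken up by O1, the C2 aryl group and the siloxy oxygen, so that an aromatic 3-bromo-4-siloxyflavylium ion results, from which bromide or tert-butoxide removes the silyl group to leave the C4 carbonyl. The closest known reactions are the dihalocarbene ring expansion of cyclic silyl enol ethers to 2-halo-2-cycloalkenones and the Ciamician–Dennstedt-type halocarbene expansion of indoles and benzofurans; a 3-siloxybenzofuran has not been used in this way. Ring C is not closed from an open chain: the six-membered pyranone arises by ring enlargement, the carbene carbon becoming C3 with its two new bonds to C2 and C4 made in the cycloaddition and the ring growing from five to six atoms in the electrocyclic opening of the bicyclo[3.1.0] unit. No stereocentre is formed in 15, and the two of 14 are transient and racemic. The step needs chemoselectivity for the furan enol ether over all other π bonds and survival of the O–Si bond until the carbene has added, which the substrate secures by carrying no prenyl alkene yet, only benzenoid rings that do not react with CBr2, and a triethylsilyl instead of a trimethylsilyl group at low temperature.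

Step 11
Reactants: 15 2-[4-(benzyloxy)phenyl]-3-bromo-6-methoxy-5,7-bis(methoxymethoxy)-4H-chromen-4-one
Product: 16 2-[4-(benzyloxy)phenyl]-3,6-dimethoxy-5,7-bis(methoxymethoxy)-4H-chromen-4-one
Conditions: Pd2(dba)3 (2.5 mol%), tBuBrettPhos (6 mol%), Cs2CO3, MeOH (5 equiv), toluene, 70 °C
Reagents that add atoms: methanol, CO
Why: Palladium-catalysed C–O cross-coupling (Buchwald-type methoxylation): zerovalent palladium should insert into the electron-poor C3–Br bond, the bulky biaryl phosphine favours C–O reductive elimination over β-hydride elimination, and the carbonate base keeps free methoxide low so that addition at C2 is held back.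

Step 12
Reactants: 16 2-[4-(benzyloxy)phenyl]-3,6-dimethoxy-5,7-bis(methoxymethoxy)-4H-chromen-4-one
Product: 17 2-(4-hydroxyphenyl)-3,6-dimethoxy-5,7-bis(methoxymethoxy)-4H-chromen-4-one
Conditions: H2 (1 atm), 10% Pd/C, EtOAc–MeOH, rt
Reagents that add atoms: none
Why: Hydrogenolysis of the benzyl aryl ether; MOM acetals, methyl ethers and the flavone enone should persist at 1 atm and room temperature, and no alkene side chain is present yet.

Step 13
Reactants: 17 2-(4-hydroxyphenyl)-3,6-dimethoxy-5,7-bis(methoxymethoxy)-4H-chromen-4-one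
Product: 18 2-(4-hydroxy-3,5-diiodophenyl)-3,6-dimethoxy-5,7-bis(methoxymethoxy)-4H-chromen-4-one
Conditions: I2 (2.2 equiv), K2CO3, MeOH–H2O, 0 °C → rt
Reagents that add atoms: iodine, II
Why: Electrophilic iodination of the phenoxide at both ortho positions (para is blocked); the fully etherified ring A is not attacked by iodine without acid or silver activation.

Step 14
Reactants: 19 prenyl chloride
Product: 21 tributyl(3-methylbut-2-en-1-yl)stannane, via prenylmagnesium chloride 20 (not isolated)
Conditions: Mg turnings, Bu3SnCl, THF, 0 °C → rt (Barbier)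
Reagents that add atoms: tributyltin chloride, CCCC[Sn](Cl)(CCCC)CCCC
Why: Barbier-type stannylation; the allylic Grignard formed in the flask is trapped by the tin chloride at its primary carbon and should give the linear prenylstannane.

Step 15
Reactants: 18 2-(4-hydroxy-3,5-diiodophenyl)-3,6-dimethoxy-5,7-bis(methoxymethoxy)-4H-chromen-4-one; 21 tributyl(3-methylbut-2-en-1-yl)stannane (3 equiv)
Product: 22 2-[4-hydroxy-3,5-bis(3-methylbut-2-en-1-yl)phenyl]-3,6-dimethoxy-5,7-bis(methoxymethoxy)-4H-chromen-4-one
Conditions: Pd(PPh3)4 (10 mol%), DMF, 90 °C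
Reagents that add atoms: none
Why: Twofold Stille cross-coupling; zerovalent palladium inserts into each C–I bond and, after allyl transfer from tin, reductive elimination at the less hindered primary allyl terminus should give the linear prenyl groups.

Step 16
Reactants: 22 2-[4-hydroxy-3,5-bis(3-methylbut-2-en-1-yl)phenyl]-3,6-dimethoxy-5,7-bis(methoxymethoxy)-4H-chromen-4-one
Product: 23 5,7-dihydroxy-2-[4-hydroxy-3,5-bis(3-methylbut-2-en-1-yl)phenyl]-3,6-dimethoxy-4H-chromen-4-one (CNP0236361.0)
Conditions: 3 M aq. HCl–MeOH, 40 °C, short reaction time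
Reagents that add atoms: none
Why: Acid-catalysed acetal solvolysis removes both MOM groups; mild acid and short time should spare the prenyl groups next to the 4'-hydroxyl from cyclisation to a chromane.

**Compound list**

1 | 2-methoxyresorcinol | COc1c(O)cccc1O | starting material
2 | 2-methoxy-1,3-bis(methoxymethoxy)benzene | COCOc1cccc(OCOC)c1OC | intermediate
3 | 2-[4-methoxy-3,5-bis(methoxymethoxy)phenyl]-4,4,5,5-tetramethyl-1,3,2-dioxaborolane | COCOc1cc(B2OC(C)(C)C(C)(C)O2)cc(OCOC)c1OC | intermediate
4 | 4-methoxy-3,5-bis(methoxymethoxy)phenol | COCOc1cc(O)cc(OCOC)c1OC | intermediate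
5 | 2-bromo-4-methoxy-3,5-bis(methoxymethoxy)phenol | COCOc1cc(O)c(Br)c(OCOC)c1OC | intermediate
6 | 4-(benzyloxy)phenylacetic acid | OC(=O)Cc1ccc(OCc2ccccc2)cc1 | starting material
7 | methyl [4-(benzyloxy)phenyl]acetate | COC(=O)Cc1ccc(OCc2ccccc2)cc1 | intermediate
8 | {[2-(4-benzyloxyphenyl)-1-methoxyethenyl]oxy}trimethylsilane (silyl ketene acetal, E/Z mixture, not isolated) | COC(O[Si](C)(C)C)=Cc1ccc(OCc2ccccc2)cc1 | intermediate
9 | methyl 2-[4-(benzyloxy)phenyl]-2-bromoacetate (racemic) | COC(=O)C(Br)c1ccc(OCc2ccccc2)cc1 | intermediate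
10 | methyl 2-[4-(benzyloxy)phenyl]-2-[2-bromo-4-methoxy-3,5-bis(methoxymethoxy)phenoxy]acetate (racemic) | COC(=O)C(Oc1cc(OCOC)c(OC)c(OCOC)c1Br)c1ccc(OCc2ccccc2)cc1 | intermediate
11 | methyl 2-[4-(benzyloxy)phenyl]-2-[2-lithio-4-methoxy-3,5-bis(methoxymethoxy)phenoxy]acetate (aryllithium, not isolated) | COC(=O)C(Oc1cc(OCOC)c(OC)c(OCOC)c1[Li])c1ccc(OCc2ccccc2)cc1 | intermediate
12 | 2-[4-(benzyloxy)phenyl]-5-methoxy-4,6-bis(methoxymethoxy)-1-benzofuran-3(2H)-one (racemic) | COCOc1cc2OC(c3ccc(OCc4ccccc4)cc3)C(=O)c2c(OCOC)c1OC | intermediate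
13 | {[2-(4-benzyloxyphenyl)-5-methoxy-4,6-bis(methoxymethoxy)-1-benzofuran-3-yl]oxy}triethylsilane | CC[Si](CC)(CC)Oc1c(-c2ccc(OCc3ccccc3)cc2)oc2cc(OCOC)c(OC)c(OCOC)c12 | intermediate
14 | gem-dibromocyclopropane fused across C2–C3 of 13: 1,1-dibromo-1a-(4-benzyloxyphenyl)-7b-(triethylsiloxy)-1a,7b-dihydrocyclopropa[b]benzofuran with the ring A methoxy and two MOM-oxy groups unchanged (cis-fused, racemic, not isolated) | CC[Si](CC)(CC)OC12C(Br)(Br)C1(c1ccc(OCc3ccccc3)cc1)Oc1cc(OCOC)c(OC)c(OCOC)c12 | intermediate
15 | 2-[4-(benzyloxy)phenyl]-3-bromo-6-methoxy-5,7-bis(methoxymethoxy)-4H-chromen-4-one | COCOc1cc2oc(-c3ccc(OCc4ccccc4)cc3)c(Br)c(=O)c2c(OCOC)c1OC | intermediate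
16 | 2-[4-(benzyloxy)phenyl]-3,6-dimethoxy-5,7-bis(methoxymethoxy)-4H-chromen-4-one | COCOc1cc2oc(-c3ccc(OCc4ccccc4)cc3)c(OC)c(=O)c2c(OCOC)c1OC | intermediate
17 | 2-(4-hydroxyphenyl)-3,6-dimethoxy-5,7-bis(methoxymethoxy)-4H-chromen-4-one | COCOc1cc2oc(-c3ccc(O)cc3)c(OC)c(=O)c2c(OCOC)c1OC | intermediate
18 | 2-(4-hydroxy-3,5-diiodophenyl)-3,6-dimethoxy-5,7-bis(methoxymethoxy)-4H-chromen-4-one | COCOc1cc2oc(-c3cc(I)c(O)c(I)c3)c(OC)c(=O)c2c(OCOC)c1OC | intermediate
19 | prenyl chloride (1-chloro-3-methylbut-2-ene) | CC(C)=CCCl | starting material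
20 | prenylmagnesium chloride (not isolated) | CC(C)=CC[Mg]Cl | intermediate
21 | tributyl(3-methylbut-2-en-1-yl)stannane | CCCC[Sn](CCCC)(CCCC)CC=C(C)C | intermediate
22 | 2-[4-hydroxy-3,5-bis(3-methylbut-2-en-1-yl)phenyl]-3,6-dimethoxy-5,7-bis(methoxymethoxy)-4H-chromen-4-one | COCOc1cc2oc(-c3cc(CC=C(C)C)c(O)c(CC=C(C)C)c3)c(OC)c(=O)c2c(OCOC)c1OC | intermediate
23 | 5,7-dihydroxy-2-[4-hydroxy-3,5-bis(3-methylbut-2-en-1-yl)phenyl]-3,6-dimethoxy-4H-chromen-4-one (CNP0236361.0) | COc1c(O)cc2oc(-c3cc(CC=C(C)C)c(O)c(CC=C(C)C)c3)c(OC)c(=O)c2c1O | target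

**Step count**

Total steps: 16. Longest linear sequence: 13 (steps 1, 2, 3, 4, 7, 8, 9, 10, 11, 12, 13, 15, 16).

**Steps most likely to fail**

1. Step 10 (the proposed new method). The silyl group may be stripped by tert-butoxide before the carbene adds, after which the enolate would be alkylated at C2 by the carbene. Alternatively the carbene may fail to add to the hindered, tetrasubstituted and partly aromatic C2=C3 bond. The fallback uses known Baker–Venkataraman chemistry, sets out from 5 and comes back to the route at 16, so that steps 8 to 11 are not needed. Bromophenol 5 is treated with n-BuLi (2.2 equiv, THF, −78 °C) to give lithium 2-lithio-4-methoxy-3,5-bis(methoxymethoxy)phenoxide F1, which is acylated with N,2-dimethoxy-N-methylacetamide to 1-[2-hydroxy-5-methoxy-4,6-bis(methoxymethoxy)phenyl]-2-methoxyethan-1-one F2. Esterification with 4-(benzyloxy)benzoyl chloride (Et3N, DMAP, CH2Cl2) should give 4-methoxy-2-(methoxyacetyl)-3,5-bis(methoxymethoxy)phenyl 4-(benzyloxy)benzoate F3. Baker–Venkataraman acyl shift (LiHMDS, THF, −78 → 0 °C) should give 1-[4-(benzyloxy)phenyl]-3-[2-hydroxy-5-methoxy-4,6-bis(methoxymethoxy)phenyl]-2-methoxypropane-1,3-dione F4. Cyclodehydration (PPTS cat., 4 Å molecular sieves, toluene, 60 °C) closes ring C by attack of the phenol oxygen on the aroyl carbonyl and should give 16 with the C3 methoxy group already in place. O1 stays fixed because the acyl group enters at the brominated carbon next to the one free hydroxyl.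

2. Step 11. Methoxide may add at C2 and open or contract the pyranone ring, or β-hydride elimination from the palladium methoxide may lead to reductive loss of bromine. The fallback sets out from 15 and comes back at 16 by making the C–O bond through boron. Miyaura borylation of 15 (PdCl2(dppf), B2pin2, KOAc, dioxane, 80 °C) should give 2-[4-(benzyloxy)phenyl]-6-methoxy-5,7-bis(methoxymethoxy)-3-(4,4,5,5-tetramethyl-1,3,2-dioxaborolan-2-yl)-4H-chromen-4-one F5. Oxidation (NaBO3·4H2O, THF–H2O, rt) should give the flavonol 2-[4-(benzyloxy)phenyl]-3-hydroxy-6-methoxy-5,7-bis(methoxymethoxy)-4H-chromen-4-one F6, and O-methylation (MeI, K2CO3, acetone) gives 16.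

3. Step 8. The acidic α-hydrogen of 10 may be transferred to t-BuLi or, between molecules, to the aryllithium, which would give the debrominated ester instead of the ketone. The fallback sets out from 4 and comes back at 12, and makes this acidic carbon the nucleophile. Ortho-formylation of 4 (MgCl2, Et3N, paraformaldehyde, MeCN, reflux) should give 2-hydroxy-5-methoxy-4,6-bis(methoxymethoxy)benzaldehyde F7. O-alkylation with 9 (K2CO3, DMF, rt) gives methyl 2-[4-(benzyloxy)phenyl]-2-[2-formyl-4-methoxy-3,5-bis(methoxymethoxy)phenoxy]acetate F8. Intramolecular aldol addition (DBU, THF, rt) closes the furan ring to methyl 2-[4-(benzyloxy)phenyl]-3-hydroxy-5-methoxy-4,6-bis(methoxymethoxy)-2,3-dihydro-1-benzofuran-2-carboxylate F9 (diastereomer mixture). Dess–Martin oxidation gives methyl 2-[4-(benzyloxy)phenyl]-5-methoxy-4,6-bis(methoxymethoxy)-3-oxo-2,3-dihydro-1-benzofuran-2-carboxylate F10, and Krapcho dealkoxycarbonylation (LiCl, wet DMSO, 120 °C) gives 12, from which step 9 follows.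

**Further compounds**

F1 | step 10 | lithium 2-lithio-4-methoxy-3,5-bis(methoxymethoxy)phenoxide | [Li]Oc1cc(OCOC)c(OC)c(OCOC)c1[Li]
F2 | step 10 | 1-[2-hydroxy-5-methoxy-4,6-bis(methoxymethoxy)phenyl]-2-methoxyethan-1-one | COCC(=O)c1c(O)cc(OCOC)c(OC)c1OCOC
F3 | step 10 | 4-methoxy-2-(methoxyacetyl)-3,5-bis(methoxymethoxy)phenyl 4-(benzyloxy)benzoate | COCC(=O)c1c(OC(=O)c2ccc(OCc3ccccc3)cc2)cc(OCOC)c(OC)c1OCOC
F4 | step 10 | 1-[4-(benzyloxy)phenyl]-3-[2-hydroxy-5-methoxy-4,6-bis(methoxymethoxy)phenyl]-2-methoxypropane-1,3-dione | COC(C(=O)c1ccc(OCc2ccccc2)cc1)C(=O)c1c(O)cc(OCOC)c(OC)c1OCOC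
F5 | step 11 | 2-[4-(benzyloxy)phenyl]-6-methoxy-5,7-bis(methoxymethoxy)-3-(4,4,5,5-tetramethyl-1,3,2-dioxaborolan-2-yl)-4H-chromen-4-one | COCOc1cc2oc(-c3ccc(OCc4ccccc4)cc3)c(B3OC(C)(C)C(C)(C)O3)c(=O)c2c(OCOC)c1OC
F6 | step 11 | 2-[4-(benzyloxy)phenyl]-3-hydroxy-6-methoxy-5,7-bis(methoxymethoxy)-4H-chromen-4-one | COCOc1cc2oc(-c3ccc(OCc4ccccc4)cc3)c(O)c(=O)c2c(OCOC)c1OC
F7 | step 8 | 2-hydroxy-5-methoxy-4,6-bis(methoxymethoxy)benzaldehyde | O=Cc1c(O)cc(OCOC)c(OC)c1OCOC
F8 | step 8 | methyl 2-[4-(benzyloxy)phenyl]-2-[2-formyl-4-methoxy-3,5-bis(methoxymethoxy)phenoxy]acetate | COC(=O)C(Oc1cc(OCOC)c(OC)c(OCOC)c1C=O)c1ccc(OCc2ccccc2)cc1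
F9 | step 8 | methyl 2-[4-(benzyloxy)phenyl]-3-hydroxy-5-methoxy-4,6-bis(methoxymethoxy)-2,3-dihydro-1-benzofuran-2-carboxylate | COC(=O)C1(c2ccc(OCc3ccccc3)cc2)Oc2cc(OCOC)c(OC)c(OCOC)c2C1O
F10 | step 8 | methyl 2-[4-(benzyloxy)phenyl]-5-methoxy-4,6-bis(methoxymethoxy)-3-oxo-2,3-dihydro-1-benzofuran-2-carboxylate | COC(=O)C1(c2ccc(OCc3ccccc3)cc2)Oc2cc(OCOC)c(OC)c(OCOC)c2C1=O
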